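The bench chemist's rule comes first: target made equals early rate times time. Try it on the two runs below, then find where it stops.

common to all: partner 0.160 M

|  | substrate | catalyst | time |
|---|---|---|---|
| noon | 0.0800 M | 0.00400 M |  |
| midnight | 0.160 M | 0.00400 M |  |
| spring | 0.240 M | 0.00130 M | 17 min |

- noon run (time / min: [target] / M): 0.61: 0.00269; 1.8: 0.00684; 3.5: 0.01199; 5.6: 0.01628; 8.0: 0.02035; 11: 0.02368; 14: 0.02482; 17: 0.02622
- midnight run (time / min: [target] / M): 0.61: 0.00452; 1.8: 0.01231; 3.5: 0.02131; 5.6: 0.02966; 8.0: 0.03768; 11: 0.04354; 14: 0.04783; 17: 0.05047

(readings scatter by 2 × 10⁻⁴ M)

- Overall: substrate + partner -> target, with catalyst as catalyst.
- Constant volume, constant temperature.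
- The analysis sees a species whether free or bound.
- An order is taken over about fifteen percent of the charge, up and down.

- reaction order in [substrate] at the outset, round the charge of the noon run, defined at two percent of the substrate turned into target (one fixed amount of target, the same in the runs compared)
- target in the spring run at 17 min, as a share of the substrate charged

Take the early rate as the reading at 1.8 min divided by that time:

midnight run: 0.00684 M min⁻¹
noon run: 0.00380 M min⁻¹

Now find the border in the midnight run. Its last slope is 8.80 × 10⁻⁴ M min⁻¹, which is 12.9% of the early rate, while the target read stands at 31.5% of the substrate charged. Square the share not read as target, for a rate that follows both substrate and partner at their equal charges in the midnight run, and you still get 46.9%, more than the rate kept. So the straight line fails, and the clock must be replaced: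

midnight run: 7.38 min
noon run: 6.90 min

Call this the working time: the minutes at the early rate that yield the last reading. Follow the target the early rate promises by 17 min in the midnight run: 43.4% of it is read. At 17 min the midnight run holds twice the target of the noon run, yet its working time reads 7.38 min against 6.90 min in the noon run, so carry it over.

My order over the doubling, from those early rates, is 0.848. Assume first order in catalyst, which these runs leave untested, and scale to the spring run:

early rate: 0.00313 M min⁻¹
target at 17 min: 0.0231 M, or 9.64% of the substrate charged

Partner is the limiting reagent in the spring run, and this target stays below its charge. The forecast, reckoned separately, gives 0.84 and 10% and reads the fall thus: “this is time-based catalyst death, not product inhibition”.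

The flask gives an order of 0.95 and 13.1% in the spring run, both forecast values holding within their margins. The apparent early order in catalyst in the noon run is 1.0.

    catalyst + substrate + partner → target + catalyst (129.0 M⁻² min⁻¹)
    substrate + partner ⇌ idle substrate-reagent adduct, settled at all times (2.520 M⁻¹)
    target + partner → side product (0.4962 M⁻¹ min⁻¹)

Now use the working time once more. The spring target of 0.0314 M, divided by my early rate, gives 10.0 min of working time in the spring run, against 7.38 min in the midnight run.

The runs were computed with made-up constants.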